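Assumption: benzyl docosanoate has no stereocentre, so the "single enantiomer" is simply the achiral compound and no stereocontrol is needed.

**Retrosynthetic overview**
1. Target 5 is acyclic and achiral: no rings are formed and no stereocentres are set. The benzyl ester C–O bond is bought in, not made.
2. Key disconnection is C2–C3. The ester α-carbon is the acceptor (an a2, enolonium-type synthon) in the form of benzyl bromoacetate 2; the C20 chain is the donor, B-icosyl-9-BBN 3.
3. Borane 3 comes from icos-1-ene 1 by anti-Markovnikov hydroboration with 9-BBN in the same flask.
4. The C–C bond forms by boron-ate formation and 1,2-alkyl migration with loss of bromide, so the whole route is one operation (C20 + C2 = C22).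

**Route**

Step 1
Reactants: 1 icos-1-ene (1-eicosene); 2 benzyl bromoacetate
Product: 5 benzyl docosanoate, via B-icosyl-9-BBN 3 (not isolated), via alpha-boryl ester 4 (not isolated)
Conditions: 1 (1.05 equiv), 9-BBN (0.5 M in THF, 1.0 equiv), THF, 0 °C → rt, 3 h; then 2 (1.0 equiv), t-BuOH, 0 °C; KOt-Bu (1.0 M in t-BuOH, 1.0 equiv) added dropwise, 0 °C, 1 h; aq. NH4Cl; SiO2 (hexanes/EtOAc), recrystallise
Reagents that add atoms: none
Why: 9-BBN hydroborates the terminal alkene with >99:1 anti-Markovnikov selectivity, and the B-alkyl-9-BBN then undergoes the Brown α-alkylation of an α-bromo ester, in which the bromoacetate enolate adds to boron, the primary icosyl group migrates 1,2 from boron to the α-carbon with loss of bromide, and t-BuOH protonates the resulting boron enolate; no stereocentre is created.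

**Compound list**
1 | icos-1-ene (1-eicosene) | CCCCCCCCCCCCCCCCCCC=C | starting material
2 | benzyl bromoacetate (benzyl 2-bromoacetate) | BrCC(=O)OCc1ccccc1 | starting material
3 | 9-icosyl-9-borabicyclo[3.3.1]nonane (B-icosyl-9-BBN) | CCCCCCCCCCCCCCCCCCCCB1C2CCCC1CCC2 | intermediate
4 | benzyl 2-(9-borabicyclo[3.3.1]nonan-9-yl)docosanoate (racemic, transient; in equilibrium with its O-boron enolate) | CCCCCCCCCCCCCCCCCCCCC(B1C2CCCC1CCC2)C(=O)OCc1ccccc1 | intermediate
5 | benzyl docosanoate | CCCCCCCCCCCCCCCCCCCCCC(=O)OCc1ccccc1 | target

**Total step count:** 1
**Longest linear sequence:** 1

**Steps most likely to fail**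
The route has a single step, so step 1 is the only one that can be ranked.

Step 1. The risks are all in the second stage. One of the cyclooctyl B–C bonds could migrate instead of the icosyl group. The bromoacetate could be consumed by the base before it reaches boron (self-condensation or substitution by tert-butoxide). The benzyl ester could be partly exchanged to the tert-butyl ester.

Fallback: this sets out from 1 and 2 and replaces the boron-ate migration with a radical addition. The electrophilic α-ester radical from 2 is added to the terminal alkene of 1 by bromine atom-transfer radical addition (Et3B/air initiation, CH2Cl2, rt). This gives benzyl 4-bromodocosanoate F1 as a racemate. The secondary bromide is then removed with Bu3SnH (Et3B/air, toluene, rt). The mild temperature avoids closure of the γ-bromo ester to the γ-lactone, and the benzyl ester is untouched. The stereocentre at C4 disappears in this reduction. The fallback comes back to the route at 5.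

**Further compounds**
F1 | step 1 | benzyl 4-bromodocosanoate (racemic) | CCCCCCCCCCCCCCCCCCC(Br)CCC(=O)OCc1ccccc1
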